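## The problem

Target 25 is a depsidone: two benzene rings joined twice, by a diaryl ether and by an aryl ester, so that a seven-membered dioxepinone lies between them. Ring A is numbered here as the 2H-chromene it belongs to (O1, C2 to C4, C4a, C5 to C8, C8a) and ring B as a benzoyl unit (C1′ to C6′). The ether runs from C6 to C2′ and the ester from the C5 oxygen to the C1′ carboxyl. Ring A has no hydrogen: in order it carries the pyran oxygen (C8a), a free hydroxyl (C8), a prenyl group (C7), the aryloxy group (C6), the acyloxy group (C5) and the pyran carbon (C4a). Ring B has three oxygens that must be told apart, and its ether oxygen sits between a prenyl group and the carboxyl, so the ether bond links two carbons that are each flanked on both sides. There is no stereocentre, so no centre can control another; the task is one of regiochemistry. Prenyl groups beside free phenols close to chromans in acid, the chromene double bond is sensitive to acid and electrophiles, the aryl ester is opened by alkoxide or hydroxide, the hydroquinone stage of ring A is air-sensitive, and hydrogenation is excluded. The enabling feature is the para pair of oxygens at C5 and C8: C8, C8a and C4a match the carbene carbon and enol ether carbons of a dihydropyranyl carbene complex, C5 a CO carbon, and C6 and C7 (aryloxy, prenyl) the two carbons of an alkyne. This is the pattern of a Dötz benzannulation, which makes ring A with the ring B oxygen already attached.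

## Retrosynthesis

The last operation removes the two methoxymethyl groups from the ring B oxygens of 24 (two O–CH2 bonds). Masking these phenols to the end is preferred to lactonising a free polyphenol, whose 2,4,6-trioxygenated acid would be prone to decarboxylation and intermolecular acylation. Acetal ethers are chosen over benzyl ethers (hydrogenolysis would reduce the prenyl groups) and aryl silyl ethers (lost in the basic steps). The forward step must be an acid treatment mild enough for two prenyl groups, the chromene and the aryl ester.

In 24 the lactone C(=O)–O bond at the C5 oxygen is cut to give hydroquinone acid 23, which is traced to allyl ester 22. The ester is cut before the ether because the ether joins two crowded carbons, whereas the ester closes readily once both partners sit on the same ether oxygen. Only the C5 hydroxyl of 23 can reach the carboxyl, so the C8 hydroxyl needs no protection. An allyl ester is preferred to a methyl ester: a benzoate with two ortho substituents would need hot hydroxide, which the air-sensitive hydroquinone would not tolerate, while palladium-catalysed deallylation is neutral. The forward steps ask for deallylation that leaves the prenyl groups alone and a carbodiimide lactonisation at high dilution.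

The free C8 hydroxyl of 22 is traced to the C8 methyl ether of phenol 20, passing through quinone 21. The methyl group is the alkoxy substituent of the carbene complex and arrives with the benzannulation. A 4-methoxyphenol can be unmasked without Lewis acid, by oxidation to the quinone and reduction. This must happen while the carboxyl is still an ester, since a free acid could add to the oxidised ring. The forward step needs an oxidant that spares the prenyl groups and the chromene.

The C3=C4 double bond of 20 is traced to the C4 silyloxy group of chroman 18, through chromanol 19. The double bond cannot be present earlier, because the enol ether double bond of the pyran fragment is consumed in forming ring A; the C4 oxygen is the handle that restores unsaturation. Elimination is placed directly after the key step because in 18 no free phenol stands next to a prenyl group, so the acid it needs is harmless there.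

Ring A of 18 is cut along three C–C bonds, C7–C8, C5–C6 and C4a–C5. This gives carbene complex 7 (C8 with its methoxy group, C8a, C4a and, as a CO ligand, C5) and ynol ether 16 (C6 and C7). Forming the C6–O–C2′ ether between complete rings would meet the doubly flanked bond directly, and substituting a preformed ring A position by position would need many regiocontrolled aromatic substitutions. This cut instead builds the hexasubstituted ring and fixes all six positions in one step, with the ether oxygen carried in on the alkyne. The precursors are much simpler: 7 has one ring and no arene, and 16 is ring B with an alkynyl ether. The forward reaction must insert the alkyne with the aryloxy carbon next to the CO-derived carbon, which the polarity of the ynol ether favours.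

Ynol ether 16 is cut at the bond between the alkyne carbon and the prenyl CH2 and at the O–C(sp) bond, leading through dichlorovinyl ether 13 to phenol 11 and trichloroethene 12. Making the aryl–oxygen–carbon link here turns the hindered ether problem into O-vinylation of a phenol with a small two-carbon electrophile. The forward steps need an alkyllithium that acts on the dichlorovinyl group faster than on the ester, and prenylation of the acetylide at the primary carbon.

Phenol 11 is traced by removal of the two acetal groups to triol 10, by the C3′–prenyl bond to ester 9, and by the ester C–O bond to acid 8. In 9 the two free ring positions are equivalent, so only one mono-C-prenyl isomer can form. In 10 the hydroxyl between prenyl and ester is the most hindered and is expected to stay free when the other two are protected; it is the oxygen needed for the ynol ether. The forward steps require C- over O-alkylation of a phloroglucinol-type anion and steric discrimination between two ester-chelated hydroxyls.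

Complex 7 is cut at the chromium–carbon double bond and at the bond from the carbene carbon to C6 of the pyran, giving silyl ether 3 and Cr(CO)6 4 (one CO ligand becomes the carbene carbon). Ether 3 comes from alcohol 2 and this from dihydropyranone 1 by 1,2-reduction. Reduction is preferred to ketalisation of 1, because a ketal of this vinylogous ester is hard to form and would be a vinylogous orthoester. The silyloxy pattern is that of a protected glycal, for which lithiation next to the ring oxygen is established. The forward steps ask for deprotonation at the enol ether carbon and O-methylation of the acylchromate.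

## Roads not taken

Alternative 1: Both links between the rings, the C6–O ether and the lactone C(=O)–O bond, are traced to one benzophenone A2, in which the ring B carbonyl carbon is bonded to C6 of a ring A hydroquinone. In the forward step Ag2O would oxidise the hydroquinone to the aroylquinone, the free C2′ hydroxyl would add to the aroyl-bearing quinone carbon, and the acyl group would then shift from that carbon to the neighbouring C5 oxygen. This would give A1, which is the same substance as 24 of the chosen route.
- Merits: it is biomimetic, forms ether and ester in one operation, needs no chromium and no ynol ether, and ends one deprotection from the target. In the endgame it is shorter than the chosen plan, which needs four steps after its key step to reach the same compound.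
- Weak points: A2 is a ketone between two rings with four ortho substituents, so its assembly by acylation or by aryl-metal addition and oxidation is where hindrance is greatest. Ring A, fully substituted and already carrying chromene and prenyl, must be built first by separate arene chemistry. The prenylquinone stage can also tautomerise towards quinone methides.
- Comparison: the chosen plan offsets the longer endgame by constructing ring A, with all six substituents placed, in the same step that attaches ring B, from two fragments made by routine chemistry.

Alternative 2: The pyran ring is cut at C4–C4a and O1–C2, back to dihydroxyquinone A4 and enal A5. In the forward step the free quinone C–H of A4 condenses with the aldehyde of A5 (Knoevenagel type) and the dienone oxygen closes onto the dimethyl-bearing carbon by oxa-6π electrocyclisation, giving pyranoquinone A3.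
- Merits: two cheap components, no stoichiometric metal, and the chromene at its final oxidation level, so there is no C4 oxygen to carry and remove. For the pyran alone this is the better route; the chosen plan spends steps 1, 2 and 10 on that oxygen.
- Weak points: closure can occur onto either oxygen flanking the new alkylidene, giving para- and ortho-quinone isomers. More seriously, A3 still lacks ring B. Its C6 hydroxyl would have to become a diaryl ether to a ring B carbon flanked by prenyl and carboxyl, or be turned into a leaving group for displacement by a hindered, hydrogen-bonded ring B phenoxide. That step decides the route and remains unsolved.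
- Comparison: the chosen plan avoids this by making the aryl–oxygen bond before ring A exists, as an O-alkynylation of a phenol.

Alternative 3: The C2′–O ether bond and the C1′–carboxyl bond are cut together. The aryne released by fluoride from silyl triflate A7 would be attacked by the caesium phenoxide of ring A phenol A8 at the aryne carbon next to the prenyl group, and the resulting aryl anion would take up carbon dioxide A9 to give acid A6.
- Merits: one step makes the ether and installs the carboxyl, no carboxyl protecting group is needed, and the alkoxy group beside the aryne directs the nucleophile to the required carbon. If A7 and A8 were available, fragment coupling would be more convergent than in the chosen plan.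
- Weak points: the nucleophile is a phenoxide with two ortho substituents on a hexasubstituted ring, and the aryne carbon to be attacked is itself flanked by a prenyl group. Protonation of the aryl anion and ene or cycloaddition reactions of the aryne with the prenyl and chromene double bonds compete with carboxylation. A8 needs its own synthesis with the C6 oxygen differentiated from C5 and C8. In A6 all four phenols carry the same acetal, so lactonisation would have to follow a global acid deprotection of a decarboxylation-prone polyphenolic acid.
- Comparison: in the chosen plan ring A arises in the coupling step, the aryl–oxygen bond is made at an sp carbon, and the C5 and C8 oxygens emerge already differentiated as hydroxyl and methoxy.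

Key step: step 9

Assumption: dihydropyranone 1 is taken as a purchasable building block, and compounds 2, 3, 5 to 7 and 17 to 19 are racemic at the oxygen-bearing C4, a spectator centre that becomes sp2 in step 10.

## Route

Step 1
Reactants: 1 2,2-dimethyl-2,3-dihydro-4H-pyran-4-one
Product: 2 2,2-dimethyl-3,4-dihydro-2H-pyran-4-ol (racemic)
Conditions: NaBH4, CeCl3·7H2O, MeOH, -78 to 0 °C; basic work-up, crude used directly
Reagents that add atoms: none
Why: Luche 1,2-reduction of a vinylogous ester, the standard route from dihydropyranones to glycal-type allylic alcohols; the new stereocentre is formed without control (racemic) and is destroyed in step 10.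

Step 2
Reactants: 2 2,2-dimethyl-3,4-dihydro-2H-pyran-4-ol
Product: 3 2,2-dimethyl-4-(triisopropylsilyloxy)-3,4-dihydro-2H-pyran (racemic)
Conditions: TIPSCl, imidazole, DMF, 40 °C
Reagents that add atoms: triisopropylsilyl chloride, CC(C)[Si](Cl)(C(C)C)C(C)C
Why: Silylation of a secondary allylic alcohol under basic conditions that spare the acid-labile enol ether; the triisopropylsilyl group is chosen because, unlike a methyl-bearing silyl group, it resists metalation in the following t-BuLi step.

Step 3
Reactants: 3 2,2-dimethyl-4-(triisopropylsilyloxy)-3,4-dihydro-2H-pyran; 4 chromium hexacarbonyl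
Product: 7 pentacarbonyl{methoxy[2,2-dimethyl-4-(triisopropylsilyloxy)-3,4-dihydro-2H-pyran-6-yl]methylidene}chromium (racemic), via vinyllithium 5 (not isolated), via lithium acylchromate 6 (not isolated)
Conditions: t-BuLi, THF, -78 to 0 °C; Cr(CO)6, THF, 0 °C to rt; MeOTf, CH2Cl2, 0 °C
Reagents that add atoms: methyl trifluoromethanesulfonate, COS(=O)(=O)C(F)(F)F
Why: Fischer carbene synthesis: the vinylic C–H next to the ring oxygen is removed by t-BuLi as in the C1-lithiation of silylated glycals, the vinyllithium adds to a CO ligand of zerovalent chromium, and the acylchromate is O-methylated by the hard methylating agent.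

Step 4
Reactants: 8 2,4,6-trihydroxybenzoic acid
Product: 9 allyl 2,4,6-trihydroxybenzoate
Conditions: allyl bromide, KHCO3, DMF, rt
Reagents that add atoms: allyl bromide, C=CCBr
Why: Carboxylate O-alkylation: hydrogen carbonate deprotonates only the carboxylic acid, so the ester forms without etherification of the phenols, and room temperature avoids decarboxylation.

Step 5
Reactants: 9 allyl 2,4,6-trihydroxybenzoate
Product: 10 allyl 2,4,6-trihydroxy-3-(3-methylbut-2-en-1-yl)benzoate
Conditions: prenyl bromide, DBU, THF, 0 °C to rt
Reagents that add atoms: prenyl bromide (1-bromo-3-methylbut-2-ene), CC(C)=CCBr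
Why: C-Alkylation of a phloroglucinol-type phenoxide, as used for C-prenylation of acylphloroglucinols; C3′ and C5′ of 9 are equivalent, so only one mono-C-prenyl isomer can form, and limiting the halide holds back double alkylation.

Step 6
Reactants: 10 allyl 2,4,6-trihydroxy-3-(3-methylbut-2-en-1-yl)benzoate
Product: 11 allyl 2-hydroxy-4,6-bis(methoxymethoxy)-3-(3-methylbut-2-en-1-yl)benzoate
Conditions: MOMCl (2.1 equiv), i-Pr2NEt, CH2Cl2, 0 °C
Reagents that add atoms: chloromethyl methyl ether, COCCl
Why: Williamson-type acetal etherification: the para hydroxyl reacts first and, of the two ester-chelated ortho hydroxyls, the one not flanked by the prenyl group reacts next, so the most hindered hydroxyl (C2′) should remain free.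

Step 7
Reactants: 11 allyl 2-hydroxy-4,6-bis(methoxymethoxy)-3-(3-methylbut-2-en-1-yl)benzoate; 12 trichloroethene
Product: 13 allyl 2-{[(E)-1,2-dichloroethenyl]oxy}-4,6-bis(methoxymethoxy)-3-(3-methylbut-2-en-1-yl)benzoate
Conditions: K2CO3, DMF, 70 °C
Reagents that add atoms: none
Why: Base-mediated O-vinylation of a phenol with trichloroethene (elimination to dichloroethyne and anti addition of the phenoxide), the established entry to aryl (E)-1,2-dichlorovinyl ethers; the small linear electrophile tolerates the two ortho substituents.

Step 8
Reactants: 13 allyl 2-{[(E)-1,2-dichloroethenyl]oxy}-4,6-bis(methoxymethoxy)-3-(3-methylbut-2-en-1-yl)benzoate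
Product: 16 allyl 4,6-bis(methoxymethoxy)-3-(3-methylbut-2-en-1-yl)-2-[(5-methylhex-4-en-1-yn-1-yl)oxy]benzoate, via chloroethynyl ether 14 (not isolated), via lithium acetylide 15 (not isolated)
Conditions: n-BuLi (2.1 equiv, slow addition), THF/Et2O, -95 to -78 °C; CuI (10 mol%), prenyl bromide, DMPU, -78 to 0 °C; basic work-up
Reagents that add atoms: prenyl bromide (1-bromo-3-methylbut-2-ene), CC(C)=CCBr
Why: Ynol ether synthesis from a 1,2-dichlorovinyl ether: dehydrochlorination gives 14, chlorine–lithium exchange gives 15, and copper-catalysed SN2 allylation gives the skipped enyne. Vinylic deprotonation and halogen–lithium exchange are expected to outrun addition to the doubly ortho-substituted benzoate at this temperature, as in low-temperature exchange reactions run in the presence of esters.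

Step 9
Reactants: 7 pentacarbonyl{methoxy[2,2-dimethyl-4-(triisopropylsilyloxy)-3,4-dihydro-2H-pyran-6-yl]methylidene}chromium; 16 allyl 4,6-bis(methoxymethoxy)-3-(3-methylbut-2-en-1-yl)-2-[(5-methylhex-4-en-1-yn-1-yl)oxy]benzoate
Product: 18 allyl 2-{[5-hydroxy-8-methoxy-2,2-dimethyl-7-(3-methylbut-2-en-1-yl)-4-(triisopropylsilyloxy)-3,4-dihydro-2H-chromen-6-yl]oxy}-4,6-bis(methoxymethoxy)-3-(3-methylbut-2-en-1-yl)benzoate (racemic), via tricarbonylchromium arene complex 17 (not isolated)
Conditions: THF (degassed), 50 °C, Ar, 7 in slight excess; then air, Et2O, rt
Reagents that add atoms: none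
Why: Dötz benzannulation (3+2+1) of an alkenyl(alkoxy)carbene complex of zerovalent chromium; the closest precedent is the reaction of dihydropyranyl and glycal-derived methoxycarbene complexes with alkynes to give chroman hydroquinone monomethyl ethers, and alkynes with an allylic substituent are established partners. The polarised ynol ether 16 attacks the electrophilic carbene carbon of 7 through its prenyl-bearing carbon, with or after loss of one CO, so insertion gives a vinylcarbene whose metal-bound carbon carries the aryloxy group; CO insertion then forms a chromium-bound dienylketene. Ring A closes by 6π-electrocyclisation of this ketene onto the enol ether β-carbon of the dihydropyran, and tautomerisation gives the phenol as its Cr(CO)3 complex 17, from which air releases 18. The three new C–C bonds are C8–C7 (carbene carbon to alkyne), C6–C5 (alkyne to CO) and C5–C4a (CO to pyran carbon), and the six ring atoms are the carbene carbon, both alkyne carbons, one CO carbon and the two enol ether carbons. No stereocentre is formed; the silyloxy-bearing carbon is a racemic spectator. The selectivity needed is the alkyne orientation, aryloxy carbon next to the CO-derived carbon. It is secured electronically by the ynol ether polarisation and by oxygen stabilisation of the new carbene carbon, the same bias that governs ynamine insertions. The slight excess of 7 guards against uptake of a second alkyne.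

Step 10
Reactants: 18 allyl 2-{[5-hydroxy-8-methoxy-2,2-dimethyl-7-(3-methylbut-2-en-1-yl)-4-(triisopropylsilyloxy)-3,4-dihydro-2H-chromen-6-yl]oxy}-4,6-bis(methoxymethoxy)-3-(3-methylbut-2-en-1-yl)benzoate
Product: 20 allyl 2-{[5-hydroxy-8-methoxy-2,2-dimethyl-7-(3-methylbut-2-en-1-yl)-2H-chromen-6-yl]oxy}-4,6-bis(methoxymethoxy)-3-(3-methylbut-2-en-1-yl)benzoate, via chroman-4-ol 19 (not isolated)
Conditions: HF·pyridine, pyridine, THF, 0 °C to rt; then PPTS (cat.), toluene, 60 °C
Reagents that add atoms: none
Why: Fluoride desilylation followed by acid-catalysed E1 dehydration of the benzylic chroman-4-ol (cation stabilised by the ring oxygen and the C5 hydroxyl), the usual route from chromanols to 2,2-dimethyl-2H-chromenes. Acidic fluoride is used instead of a basic fluoride source so that no phenoxide forms beside the allyl ester, and no free phenol is ortho to a prenyl group at this stage.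

Step 11
Reactants: 20 allyl 2-{[5-hydroxy-8-methoxy-2,2-dimethyl-7-(3-methylbut-2-en-1-yl)-2H-chromen-6-yl]oxy}-4,6-bis(methoxymethoxy)-3-(3-methylbut-2-en-1-yl)benzoate
Product: 22 allyl 2-{[5,8-dihydroxy-2,2-dimethyl-7-(3-methylbut-2-en-1-yl)-2H-chromen-6-yl]oxy}-4,6-bis(methoxymethoxy)-3-(3-methylbut-2-en-1-yl)benzoate, via chromenequinone 21 (not isolated)
Conditions: PhI(OAc)2 (1.1 equiv), MeCN/H2O (4:1), 0 °C; then aq. Na2S2O4, EtOAc, rt, Ar
Reagents that add atoms: water, O
Why: Oxidative demethylation of a 4-methoxyphenol to the para-quinone (water adds para to the oxidised phenol and methanol is lost) followed by dithionite reduction, a net unmasking of the C8 hydroxyl. The aryloxyquinone 21 is a vinylogous aryl ester and is therefore reduced without isolation.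

Step 12
Reactants: 22 allyl 2-{[5,8-dihydroxy-2,2-dimethyl-7-(3-methylbut-2-en-1-yl)-2H-chromen-6-yl]oxy}-4,6-bis(methoxymethoxy)-3-(3-methylbut-2-en-1-yl)benzoate
Product: 23 2-{[5,8-dihydroxy-2,2-dimethyl-7-(3-methylbut-2-en-1-yl)-2H-chromen-6-yl]oxy}-4,6-bis(methoxymethoxy)-3-(3-methylbut-2-en-1-yl)benzoic acid
Conditions: Pd(PPh3)4 (5 mol%), morpholine, degassed THF, rt; dilute citric acid work-up, crude used directly
Reagents that add atoms: none
Why: Tsuji–Trost deallylation: zerovalent palladium ionises the allyl ester and morpholine traps the allyl fragment; acetal ethers, the trisubstituted prenyl alkenes and the chromene are inert.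

Step 13
Reactants: 23 2-{[5,8-dihydroxy-2,2-dimethyl-7-(3-methylbut-2-en-1-yl)-2H-chromen-6-yl]oxy}-4,6-bis(methoxymethoxy)-3-(3-methylbut-2-en-1-yl)benzoic acid
Product: 24 bis(methoxymethyl) ether of 25 at the two ring B oxygens (depsidone lactone between the C1′ carboxyl and the C5 oxygen, C8 hydroxyl free)
Conditions: DCC, DMAP (cat.), CH2Cl2, high dilution, 0 °C to rt
Reagents that add atoms: none
Why: Carbodiimide (Steglich) lactonisation, the classical closure of depsidones from 2-aryloxybenzoic acids. Only the C5 hydroxyl can reach the activated carboxyl (seven-membered ring), the C8 hydroxyl being para to it, and dilution suppresses intermolecular acylation.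

Step 14
Reactants: 24 bis(methoxymethyl) ether of 25
Product: 25 CNP0263700.0, the depsidone with free hydroxyls at C8, C4′ and C6′, prenyl groups at C7 and C3′ and the fused 2,2-dimethyl-2H-pyran on ring A
Conditions: HCl (about 1 M in MeOH), MeOH/THF, rt to 40 °C
Reagents that add atoms: none
Why: Acid-catalysed acetal exchange of the two aryl methoxymethyl ethers with methanol, routinely applied to prenylated phenols and 2,2-dimethylchromenes; the mild temperature is meant to avoid closure of a prenyl group onto a neighbouring hydroxyl.

## Compound list

1 | 2,2-dimethyl-2,3-dihydro-4H-pyran-4-one | CC1(C)CC(=O)C=CO1 | starting material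
2 | 2,2-dimethyl-3,4-dihydro-2H-pyran-4-ol (racemic) | CC1(C)CC(O)C=CO1 | intermediate
3 | 2,2-dimethyl-4-(triisopropylsilyloxy)-3,4-dihydro-2H-pyran (racemic) | CC1(C)CC(O[Si](C(C)C)(C(C)C)C(C)C)C=CO1 | intermediate
4 | chromium hexacarbonyl, Cr(CO)6 | O=C=[Cr](=C=O)(=C=O)(=C=O)(=C=O)=C=O | starting material
5 | [2,2-dimethyl-4-(triisopropylsilyloxy)-3,4-dihydro-2H-pyran-6-yl]lithium (racemic) | [Li]C1=CC(O[Si](C(C)C)(C(C)C)C(C)C)CC(C)(C)O1 | intermediate (not isolated)
6 | lithium pentacarbonyl{[2,2-dimethyl-4-(triisopropylsilyloxy)-3,4-dihydro-2H-pyran-6-yl]carbonyl}chromate (racemic) | [Li+].[O-]C(C1=CC(O[Si](C(C)C)(C(C)C)C(C)C)CC(C)(C)O1)=[Cr](=C=O)(=C=O)(=C=O)(=C=O)=C=O | intermediate (not isolated)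
7 | pentacarbonyl{methoxy[2,2-dimethyl-4-(triisopropylsilyloxy)-3,4-dihydro-2H-pyran-6-yl]methylidene}chromium (racemic) | COC(C1=CC(O[Si](C(C)C)(C(C)C)C(C)C)CC(C)(C)O1)=[Cr](=C=O)(=C=O)(=C=O)(=C=O)=C=O | intermediate
8 | 2,4,6-trihydroxybenzoic acid | OC(=O)c1c(O)cc(O)cc1O | starting material
9 | allyl 2,4,6-trihydroxybenzoate | C=CCOC(=O)c1c(O)cc(O)cc1O | intermediate
10 | allyl 2,4,6-trihydroxy-3-(3-methylbut-2-en-1-yl)benzoate | C=CCOC(=O)c1c(O)cc(O)c(CC=C(C)C)c1O | intermediate
11 | allyl 2-hydroxy-4,6-bis(methoxymethoxy)-3-(3-methylbut-2-en-1-yl)benzoate | C=CCOC(=O)c1c(OCOC)cc(OCOC)c(CC=C(C)C)c1O | intermediate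
12 | trichloroethene | ClC=C(Cl)Cl | starting material
13 | allyl 2-{[(E)-1,2-dichloroethenyl]oxy}-4,6-bis(methoxymethoxy)-3-(3-methylbut-2-en-1-yl)benzoate | C=CCOC(=O)c1c(OCOC)cc(OCOC)c(CC=C(C)C)c1O/C(Cl)=C\Cl | intermediate
14 | allyl 2-[(chloroethynyl)oxy]-4,6-bis(methoxymethoxy)-3-(3-methylbut-2-en-1-yl)benzoate | C=CCOC(=O)c1c(OCOC)cc(OCOC)c(CC=C(C)C)c1OC#CCl | intermediate (not isolated)
15 | lithium acetylide of allyl 2-(ethynyloxy)-4,6-bis(methoxymethoxy)-3-(3-methylbut-2-en-1-yl)benzoate | C=CCOC(=O)c1c(OCOC)cc(OCOC)c(CC=C(C)C)c1OC#C[Li] | intermediate (not isolated)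
16 | allyl 4,6-bis(methoxymethoxy)-3-(3-methylbut-2-en-1-yl)-2-[(5-methylhex-4-en-1-yn-1-yl)oxy]benzoate | C=CCOC(=O)c1c(OCOC)cc(OCOC)c(CC=C(C)C)c1OC#CCC=C(C)C | intermediate
17 | tricarbonylchromium complex of 18, Cr(CO)3 bound η6 to ring A (racemic; SMILES written with the Cr(CO)3 unit as a separate component) | COc1c(CC=C(C)C)c(Oc2c(CC=C(C)C)c(OCOC)cc(OCOC)c2C(=O)OCC=C)c(O)c2c1OC(C)(C)CC2O[Si](C(C)C)(C(C)C)C(C)C.O=C=[Cr](=C=O)=C=O | intermediate (not isolated)
18 | allyl 2-{[5-hydroxy-8-methoxy-2,2-dimethyl-7-(3-methylbut-2-en-1-yl)-4-(triisopropylsilyloxy)-3,4-dihydro-2H-chromen-6-yl]oxy}-4,6-bis(methoxymethoxy)-3-(3-methylbut-2-en-1-yl)benzoate (racemic) | COc1c(CC=C(C)C)c(Oc2c(CC=C(C)C)c(OCOC)cc(OCOC)c2C(=O)OCC=C)c(O)c2c1OC(C)(C)CC2O[Si](C(C)C)(C(C)C)C(C)C | intermediate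
19 | allyl 2-{[4,5-dihydroxy-8-methoxy-2,2-dimethyl-7-(3-methylbut-2-en-1-yl)-3,4-dihydro-2H-chromen-6-yl]oxy}-4,6-bis(methoxymethoxy)-3-(3-methylbut-2-en-1-yl)benzoate (racemic) | COc1c(CC=C(C)C)c(Oc2c(CC=C(C)C)c(OCOC)cc(OCOC)c2C(=O)OCC=C)c(O)c2c1OC(C)(C)CC2O | intermediate (not isolated)
20 | allyl 2-{[5-hydroxy-8-methoxy-2,2-dimethyl-7-(3-methylbut-2-en-1-yl)-2H-chromen-6-yl]oxy}-4,6-bis(methoxymethoxy)-3-(3-methylbut-2-en-1-yl)benzoate | COc1c(CC=C(C)C)c(Oc2c(CC=C(C)C)c(OCOC)cc(OCOC)c2C(=O)OCC=C)c(O)c2c1OC(C)(C)C=C2 | intermediate
21 | allyl 2-{[2,2-dimethyl-7-(3-methylbut-2-en-1-yl)-5,8-dioxo-5,8-dihydro-2H-chromen-6-yl]oxy}-4,6-bis(methoxymethoxy)-3-(3-methylbut-2-en-1-yl)benzoate | O=C1C(CC=C(C)C)=C(Oc2c(CC=C(C)C)c(OCOC)cc(OCOC)c2C(=O)OCC=C)C(=O)C2=C1OC(C)(C)C=C2 | intermediate (not isolated)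
22 | allyl 2-{[5,8-dihydroxy-2,2-dimethyl-7-(3-methylbut-2-en-1-yl)-2H-chromen-6-yl]oxy}-4,6-bis(methoxymethoxy)-3-(3-methylbut-2-en-1-yl)benzoate | Oc1c(CC=C(C)C)c(Oc2c(CC=C(C)C)c(OCOC)cc(OCOC)c2C(=O)OCC=C)c(O)c2c1OC(C)(C)C=C2 | intermediate
23 | 2-{[5,8-dihydroxy-2,2-dimethyl-7-(3-methylbut-2-en-1-yl)-2H-chromen-6-yl]oxy}-4,6-bis(methoxymethoxy)-3-(3-methylbut-2-en-1-yl)benzoic acid | Oc1c(CC=C(C)C)c(Oc2c(CC=C(C)C)c(OCOC)cc(OCOC)c2C(=O)O)c(O)c2c1OC(C)(C)C=C2 | intermediate
24 | bis(methoxymethyl) ether of 25 at the C4′ and C6′ oxygens (depsidone lactone closed, C8 hydroxyl free) | CC(C)=CCc1c(O)c2c(c3c1Oc1c(CC=C(C)C)c(OCOC)cc(OCOC)c1C(=O)O3)C=CC(C)(C)O2 | intermediate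
25 | CNP0263700.0: depsidone of 8-hydroxy-2,2-dimethyl-7-prenyl-2H-chromene (ether at C6, ester oxygen at C5) with a 4,6-dihydroxy-3-prenylbenzoyl unit (ether at C2′, carbonyl at C1′); no stereocentre | CC(C)=CCc1c(O)c2c(c3c1Oc1c(CC=C(C)C)c(O)cc(O)c1C(=O)O3)C=CC(C)(C)O2 | target

## Step count and least certain steps

Total step count: 14. Longest linear sequence: 11 steps (steps 4 to 14, from 8).

Step 9 (key step). The most likely failure is stalling after alkyne insertion. The new carbene carbon is stabilised by the aryloxy group, and such oxygen-stabilised vinylcarbenes insert CO thermally less readily than all-carbon ones. Prolonged heating would then lead to decomposition of the acid- and heat-sensitive ynol ether or to uptake of a second alkyne. Fallback, from 7 and 16 back to 18: the two are combined at 0 °C to room temperature in the dark and the insertion product, the pentacarbonylchromium aryloxy(dienyl)carbene complex F1, is isolated. F1 is then irradiated with visible light under CO in THF, which drives the carbene-to-ketene carbonylation photochemically (photochemical benzannulation of dienylcarbene complexes) and leads after electrocyclisation and exposure to air to 18.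

Step 8. n-BuLi, or the lithium acetylide once formed, may add to the allyl ester in competition with dehydrochlorination and chlorine–lithium exchange, and the prenyl halide may be attacked at its tertiary end. Fallback without alkyllithium, from 11 back to 16: commercial 4-methylpent-3-en-1-ol is oxidised (Dess–Martin oxidation) to 4-methylpent-3-enal F2, which is converted with CBr4 and PPh3 (Ramirez olefination) into 1,1-dibromo-5-methylhexa-1,4-diene F3. Copper-catalysed coupling of phenol 11 with F3 (CuI, 2,2′-bipyridine, K3PO4, toluene, 110 °C) gives the (Z)-bromoenol ether F4, and anti elimination of HBr with KOtBu in dioxane gives 16.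

Step 6. Discrimination between the two ester-flanking hydroxyls may be incomplete, which would place the later ynol ether on the wrong oxygen. Fallback with unambiguous regiochemistry, from 9 back to 11: 9 is bis-protected first, which can only give allyl 2-hydroxy-4,6-bis(methoxymethoxy)benzoate F5. Its remaining hydroxyl is alkylated with 3-chloro-3-methylbut-1-yne (DBU, CuCl2 cat., MeCN) to the 1,1-dimethylpropargyl ether F6. Semihydrogenation (H2, Pd/CaCO3 poisoned with Pb(OAc)2, quinoline) gives the 1,1-dimethylallyl ether F7, and aromatic Claisen rearrangement in hot toluene delivers the prenyl group to the only free ortho carbon, giving 11.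

Step 14. Acid may close a prenyl group onto the neighbouring phenol, add methanol to the chromene double bond, or methanolyse the aryl ester before both acetals are removed. Fallback without Brønsted acid, from 24 back to 25: TMSOTf and 2,2′-bipyridyl in MeCN at 0 °C convert the aryl methoxymethyl ethers (and the free C8 hydroxyl) into trimethylsilyl ethers, giving the tris(trimethylsilyl) ether F8. Neutral aqueous hydrolysis of F8 then gives 25.

## Further compounds

F1 | step 9 | pentacarbonyl{(2-allyloxycarbonyl-3,5-bis(methoxymethoxy)-6-prenylphenoxy)[1-methoxy-1-(2,2-dimethyl-4-triisopropylsilyloxy-3,4-dihydro-2H-pyran-6-yl)-5-methylhexa-1,4-dien-2-yl]methylidene}chromium (racemic, alkene geometry not fixed) | C=CCOC(=O)c1c(OCOC)cc(OCOC)c(CC=C(C)C)c1OC(C(CC=C(C)C)=C(OC)C1=CC(O[Si](C(C)C)(C(C)C)C(C)C)CC(C)(C)O1)=[Cr](=C=O)(=C=O)(=C=O)(=C=O)=C=O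
F2 | step 8 | 4-methylpent-3-enal | CC(C)=CCC=O
F3 | step 8 | 1,1-dibromo-5-methylhexa-1,4-diene | CC(C)=CCC=C(Br)Br
F4 | step 8 | allyl 2-{[(Z)-1-bromo-5-methylhexa-1,4-dien-1-yl]oxy}-4,6-bis(methoxymethoxy)-3-(3-methylbut-2-en-1-yl)benzoate | C=CCOC(=O)c1c(OCOC)cc(OCOC)c(CC=C(C)C)c1O/C(Br)=C/CC=C(C)C
F5 | step 6 | allyl 2-hydroxy-4,6-bis(methoxymethoxy)benzoate | C=CCOC(=O)c1c(O)cc(OCOC)cc1OCOC
F6 | step 6 | allyl 2-[(2-methylbut-3-yn-2-yl)oxy]-4,6-bis(methoxymethoxy)benzoate | C=CCOC(=O)c1c(OC(C)(C)C#C)cc(OCOC)cc1OCOC
F7 | step 6 | allyl 2-[(2-methylbut-3-en-2-yl)oxy]-4,6-bis(methoxymethoxy)benzoate | C=CCOC(=O)c1c(OC(C)(C)C=C)cc(OCOC)cc1OCOC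
F8 | step 14 | tris(trimethylsilyl) ether of 25 at the C8, C4′ and C6′ oxygens | CC(C)=CCc1c(O[Si](C)(C)C)c2c(c3c1Oc1c(CC=C(C)C)c(O[Si](C)(C)C)cc(O[Si](C)(C)C)c1C(=O)O3)C=CC(C)(C)O2
A1 | alternative 1 | bis(methoxymethyl) ether of the target depsidone (identical with 24) | CC(C)=CCc1c(O)c2c(c3c1Oc1c(CC=C(C)C)c(OCOC)cc(OCOC)c1C(=O)O3)C=CC(C)(C)O2
A2 | alternative 1 | [5,8-dihydroxy-2,2-dimethyl-7-(3-methylbut-2-en-1-yl)-2H-chromen-6-yl][2-hydroxy-4,6-bis(methoxymethoxy)-3-(3-methylbut-2-en-1-yl)phenyl]methanone | CC(C)=CCc1c(O)c2OC(C)(C)C=Cc2c(O)c1C(=O)c1c(O)c(CC=C(C)C)c(OCOC)cc1OCOC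
A3 | alternative 2 | 6-hydroxy-2,2-dimethyl-7-(3-methylbut-2-en-1-yl)-2H-chromene-5,8-dione | O=C1C2=C(C=CC(C)(C)O2)C(=O)C(O)=C1CC=C(C)C
A4 | alternative 2 | 2,5-dihydroxy-3-(3-methylbut-2-en-1-yl)cyclohexa-2,5-diene-1,4-dione | O=C1C(O)=C(CC=C(C)C)C(=O)C(O)=C1
A5 | alternative 2 | 3-methylbut-2-enal | CC(C)=CC=O
A6 | alternative 3 | 2-{[5,8-bis(methoxymethoxy)-2,2-dimethyl-7-(3-methylbut-2-en-1-yl)-2H-chromen-6-yl]oxy}-4,6-bis(methoxymethoxy)-3-(3-methylbut-2-en-1-yl)benzoic acid | CC(C)=CCc1c(OCOC)c2OC(C)(C)C=Cc2c(OCOC)c1Oc1c(CC=C(C)C)c(OCOC)cc(OCOC)c1C(=O)O
A7 | alternative 3 | 3,5-bis(methoxymethoxy)-6-(3-methylbut-2-en-1-yl)-2-(trimethylsilyl)phenyl trifluoromethanesulfonate | C[Si](C)(C)c1c(OS(=O)(=O)C(F)(F)F)c(CC=C(C)C)c(OCOC)cc1OCOC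
A8 | alternative 3 | 5,8-bis(methoxymethoxy)-2,2-dimethyl-7-(3-methylbut-2-en-1-yl)-2H-chromen-6-ol | CC(C)=CCc1c(OCOC)c2OC(C)(C)C=Cc2c(OCOC)c1O
A9 | alternative 3 | carbon dioxide | O=C=O
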